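**Retrosynthetic overview**
1. The target is a normal labdane (5α-H, 9α-H, 10β-CH3, 13S) with C7=C8 in ring B and acetates on C15 and C17. Only oxidation level and acetylation are adjusted at the end: diacetate ⇐ 17-ol ⇐ Δ7-17-al ⇐ 7-hydroxy-17-al.
2. Key disconnection: ring B is opened at C9–C10 and at C7–C8 in one retro radical conjugate addition/aldol step. This splits the molecule at the quaternary carbon C10 into an 11-carbon ring-A aldehyde and a 9-carbon side-chain enal.
3. Enabling feature: C8 of ring B bears the oxidised carbon C17, so C7=C8–C17 read as an enal is an aldol-condensation retron. Its β-carbon C9 is bonded to the methyl-bearing quaternary C10, the carbon that becomes a tertiary radical by Markovnikov hydrogen-atom transfer to a C1=C10 alkene of ring A.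
4. Fragments: C5 of the ring-A piece comes from CBS reduction of 2,4,4-trimethylcyclohex-2-en-1-one and a Claisen rearrangement that carries the carbinol configuration to C5. The side chain comes from (S)-citronellol (C13 from the chiral pool) by cross-metathesis with crotonaldehyde.
5. Ring order: ring A is present from the start; ring B is formed in the key step.

Key step: step 5

Remark: atoms are named with labdane numbering (ring A C1–C5/C10, ring B C5–C10, C17 on C8, C20 on C10, side chain C11–C16); the target is 5S,9R,10S,13S, and 2,4,4-trimethylcyclohex-2-en-1-one is taken as a catalogue compound.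

Step 1
Reactants: 1 (S)-citronellol [(S)-3,7-dimethyloct-6-en-1-ol]
Product: 2 (S)-citronellyl acetate [(S)-3,7-dimethyloct-6-en-1-yl acetate]
Conditions: Ac2O, pyridine, DMAP (cat), CH2Cl2, 0 °C to rt
Reagents that add atoms: acetic anhydride, CC(=O)OC(C)=O
Why: DMAP-catalysed O-acylation of the primary alcohol installs the C15 acetate that the target carries and leaves the alkene and the C13 centre (S, from the chiral pool) untouched

Step 2
Reactants: 2 (S)-citronellyl acetate; 3 (E)-but-2-enal (crotonaldehyde)
Product: 4 (3S,6E)-3-methyl-8-oxooct-6-en-1-yl acetate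
Conditions: second-generation Hoveyda–Grubbs catalyst (5 mol %), 3 (5 equiv), CH2Cl2, 40 °C
Reagents that add atoms: none
Why: Olefin cross-metathesis between the trisubstituted isopropylidene alkene and an excess of the electron-poor enal, driven by loss of volatile 2-methylbut-2-ene, should give the conjugated (E)-enal as the thermodynamic isomer while the acetate and C13 are spectators

Step 3
Reactants: 5 2,4,4-trimethylcyclohex-2-en-1-one
Product: 6 (R)-2,4,4-trimethylcyclohex-2-en-1-ol
Conditions: (S)-2-methyl-CBS-oxazaborolidine (10 mol %), BH3·SMe2, THF, −20 °C; MeOH, then aqueous work-up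
Reagents that add atoms: none
Why: Corey–Bakshi–Shibata reduction, in which the ketone binds the catalyst boron with the methyl-substituted alkene carbon as the large group and hydride is delivered from the N-bound borane, is expected to give clean 1,2-reduction to the (R)-allylic alcohol (same sense as acetophenone with the (S)-catalyst), and this carbinol centre is the only source of ring chirality

Step 4
Reactants: 6 (R)-2,4,4-trimethylcyclohex-2-en-1-ol
Product: 8 (S)-2-(2,6,6-trimethylcyclohex-2-en-1-yl)acetaldehyde, via allyl vinyl ether 7 (not isolated)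
Conditions: Pd(OCOCF3)2 (1 mol %), 4,7-diphenyl-1,10-phenanthroline (1 mol %), Et3N (cat), n-butyl vinyl ether, 75 °C; volatiles removed; toluene, 150 °C, sealed tube
Reagents that add atoms: n-butyl vinyl ether, C=COCCCC
Why: Palladium-catalysed vinyl exchange gives allyl vinyl ether 7, and its thermal Claisen rearrangement, a [3,3]-sigmatropic shift that is suprafacial on the ring allyl unit, forms the C5–C6 bond on the face from which the C1–O bond departs, so the (R)-carbinol centre becomes the (S)-centre at C5 (5α-H) and the alkene moves to C1=C10 where step 5 needs it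

Step 5
Reactants: 8 (S)-2-(2,6,6-trimethylcyclohex-2-en-1-yl)acetaldehyde; 4 (3S,6E)-3-methyl-8-oxooct-6-en-1-yl acetate
Product: 11 (13S)-15-acetoxy-7ξ-hydroxy-8ξ-labdan-17-al, via tertiary C10 radical 9 (not isolated), via Giese-adduct enolate 10 (not isolated)
Conditions: Fe(acac)3 (30 mol %), PhSiH3 (2.5 equiv), 4 (2.5 equiv), EtOH/(CH2OH)2 5:1, 40 °C
Reagents that add atoms: none
Why: Fe(acac)3 and PhSiH3 form a trivalent iron hydride that transfers a hydrogen atom to C1 of the electron-rich C1=C10 alkene of 8 (Markovnikov), the nucleophilic tertiary radical 9 adds to the β-carbon C9 of enal 4 (Giese addition, C9–C10 bond), divalent iron reduces the resulting α-formyl radical to enolate 10, and 10 adds to the C7 aldehyde (aldol, C7–C8 bond) with ethanol giving up the proton. The closest known reaction type is the MHAT-initiated radical–polar crossover annulation (Giese addition then aldol) of an alkenyl aldehyde with an α,β-unsaturated carbonyl compound, which has been used to build trans-decalins with angular methyl groups. Ring B closes in the 6-(enolexo)-exo-trig mode through a chair in which the C9 side chain is equatorial. C10 is controlled by the C5 centre: the acceptor should attack the radical from the α face, anti to the C5 CH2CHO arm and away from the syn-axial C4 methyl that shields the β face, which leaves the C20 methyl axial and β and makes the ring fusion trans (5α-H, 10β-CH3). C9 is set in the same addition, where the staggered transition state should place the formyl-bearing C8 anti to the bulky ring carbon C5 and the vinylic hydrogen in the crowded slot beside C6, which corresponds to 9α-H; the C7 and C8 centres form as mixtures that are erased in step 6. The step needs hydrogen-atom transfer to the donor alkene and not to the enal (secured by the match of the hydridic iron hydride with the electron-rich alkene), attack at C9 only (the radical then sits next to CHO), and trapping of 9 by excess 4 faster than loss of hydrogen from C5, which would scramble that centre.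

Step 6
Reactants: 11 (13S)-15-acetoxy-7ξ-hydroxy-8ξ-labdan-17-al
Product: 13 (13S)-15-acetoxylabd-7-en-17-al, via C7 mesylate 12 (not isolated)
Conditions: MsCl, Et3N, CH2Cl2, 0 °C; then DBU, rt
Reagents that add atoms: none
Why: Mesylation of the C7 alcohol followed by base-induced E1cB elimination through the aldehyde enolate gives the conjugated C7=C8 enal from every C7/C8 epimer, while C9 cannot epimerise because it is attached to the α-carbon and is not conjugated to the carbonyl group

Step 7
Reactants: 13 (13S)-15-acetoxylabd-7-en-17-al
Product: 14 (13S)-17-hydroxylabd-7-en-15-yl acetate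
Conditions: NaBH4, CeCl3·7H2O, MeOH, −20 to 0 °C
Reagents that add atoms: none
Why: Luche reduction is a fast and selective 1,2-reduction of the enal to the primary allylic alcohol at low temperature, under which the C15 acetate and the trisubstituted alkene are not expected to react

Step 8
Reactants: 14 (13S)-17-hydroxylabd-7-en-15-yl acetate
Product: 15 (13S)-labd-7-ene-15,17-diyl diacetate (target)
Conditions: Ac2O, pyridine, DMAP (cat), CH2Cl2, rt
Reagents that add atoms: acetic anhydride, CC(=O)OC(C)=O
Why: DMAP-catalysed acetylation of the unhindered primary allylic alcohol completes the diacetate without touching any stereocentre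

**Compound list**
1 | (S)-citronellol, (S)-3,7-dimethyloct-6-en-1-ol | OCC[C@@H](C)CCC=C(C)C | starting material
2 | (S)-citronellyl acetate, (S)-3,7-dimethyloct-6-en-1-yl acetate | CC(=O)OCC[C@@H](C)CCC=C(C)C | intermediate
3 | (E)-but-2-enal (crotonaldehyde) | C/C=C/C=O | starting material
4 | (3S,6E)-3-methyl-8-oxooct-6-en-1-yl acetate | CC(=O)OCC[C@@H](C)CC/C=C/C=O | intermediate
5 | 2,4,4-trimethylcyclohex-2-en-1-one | CC1=CC(C)(C)CCC1=O | starting material
6 | (R)-2,4,4-trimethylcyclohex-2-en-1-ol | O[C@@H]1CCC(C)(C)C=C1C | intermediate
7 | (R)-6-(ethenyloxy)-1,3,3-trimethylcyclohex-1-ene (allyl vinyl ether, not isolated) | C=CO[C@@H]1CCC(C)(C)C=C1C | intermediate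
8 | (S)-2-(2,6,6-trimethylcyclohex-2-en-1-yl)acetaldehyde | O=CC[C@@H]1C(C)=CCCC1(C)C | intermediate
9 | tertiary C10 radical from 8 (1,3,3-trimethyl-2-(2-oxoethyl)cyclohexyl radical, C5 as in 8; not isolated) | O=CC[C@@H]1[C](C)CCCC1(C)C | intermediate
10 | Giese-adduct enolate (7,8-seco-labdane: C7 aldehyde, C8=C17 enolate; 5α-H, 9α-H, 10β-CH3, 13S; not isolated) | CC(=O)OCC[C@@H](C)CC[C@@H](C=C[O-])[C@@]1(C)CCCC(C)(C)[C@@H]1CC=O | intermediate
11 | (13S)-15-acetoxy-7ξ-hydroxy-8ξ-labdan-17-al (5α-H, 9α-H, 10β-CH3; C7 and C8 left open, mixture) | CC(=O)OCC[C@@H](C)CC[C@H]1C(C=O)C(O)C[C@H]2C(C)(C)CCC[C@]12C | intermediate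
12 | C7 methanesulfonate of 11 (not isolated) | CC(=O)OCC[C@@H](C)CC[C@H]1C(C=O)C(OS(C)(=O)=O)C[C@H]2C(C)(C)CCC[C@]12C | intermediate
13 | (13S)-15-acetoxylabd-7-en-17-al (5α-H, 9α-H, 10β-CH3) | CC(=O)OCC[C@@H](C)CC[C@H]1C(C=O)=CC[C@H]2C(C)(C)CCC[C@]12C | intermediate
14 | (13S)-17-hydroxylabd-7-en-15-yl acetate (5α-H, 9α-H, 10β-CH3) | CC(=O)OCC[C@@H](C)CC[C@H]1C(CO)=CC[C@H]2C(C)(C)CCC[C@]12C | intermediate
15 | (13S)-labd-7-ene-15,17-diyl diacetate, (5S,9R,10S,13S) | CC(=O)OCC[C@@H](C)CC[C@H]1C(COC(C)=O)=CC[C@H]2C(C)(C)CCC[C@]12C | target

**Step count**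
Total steps: 8. Longest linear sequence: 6 steps (5 to 15 through steps 3–8, or 1 to 15 through steps 1, 2 and 5–8).

**Steps most likely to fail**

Step 5 is the greatest risk. The intermolecular addition of the hindered tertiary radical to a singly activated, β-alkylated enal may be slow. Hydrogenation or positional isomerisation of the donor alkene (the latter would also scramble C5), reduction of the enal, and weak facial discrimination at C9 could then compete. The fallback sets out from 2 and 8 and comes back to the route at 15. It replaces the enal by a doubly activated acceptor and closes ring B by olefination in a separate operation.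
- Ozonolysis of 2 (O3, CH2Cl2/MeOH, −78 °C; Me2S) gives (S)-3-methyl-6-oxohexyl acetate F1.
- Knoevenagel condensation with triethyl phosphonoacetate (TiCl4, N-methylmorpholine, THF, 0 °C) gives ethyl (6S)-8-acetoxy-2-(diethoxyphosphoryl)-6-methyloct-2-enoate F2 (E/Z mixture, both isomers serve).
- The Fe(acac)3/PhSiH3 conditions of step 5 with 8 give the open-chain 7,8-seco phosphonoacetate F3. The alkylidene phosphonoacetate is a much faster radical trap, and its bulkier C8 terminus should sharpen the preference at C9.
- Intramolecular Horner–Wadsworth–Emmons olefination onto the C7 aldehyde (LiCl, DBU, MeCN) gives ethyl (13S)-15-acetoxylabd-7-en-17-oate F4, which already has C7=C8.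
- DIBAL-H (CH2Cl2, −78 °C) reduces ester and acetate to (13S)-labd-7-ene-15,17-diol F5, and Ac2O/pyridine/DMAP gives 15.

Step 4 is second. The [3,3] shift has to form a bond to the ring carbon next to the quaternary C4. If it is slow, thermal elimination of the vinyl ether to a diene can take over. The fallback sets out from 5 and comes back at 8. It sets C5 by an anti-SN2′ allylic substitution instead of a sigmatropic shift.
- Reduction of 5 with the enantiomeric (R)-oxazaborolidine gives (S)-2,4,4-trimethylcyclohex-2-en-1-ol F6.
- Picolinoyl chloride hydrochloride, Et3N and DMAP give (S)-2,4,4-trimethylcyclohex-2-en-1-yl pyridine-2-carboxylate F7.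
- (1,3-Dioxolan-2-ylmethyl)magnesium bromide with CuBr·SMe2 (THF, −40 to 0 °C) should deliver the two-carbon unit to C5 on the face opposite to the leaving group. This gives 2-{[(1S)-2,6,6-trimethylcyclohex-2-en-1-yl]methyl}-1,3-dioxolane F8.
- Aqueous HCl in THF releases 8.

The opposite carbinol configuration together with anti delivery leads to the same C5 configuration as the suprafacial shift from 6.

Step 3 is third. Enantioface discrimination may be incomplete, because both ketone substituents are carbon chains of similar reach. This would lower the enantiomeric purity of ring A and show up as diastereomers after step 5. The fallback sets out from 5 and comes back at 6. It uses kinetic resolution instead of asymmetric reduction.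
- NaBH4/CeCl3·7H2O (MeOH, 0 °C) gives racemic 2,4,4-trimethylcyclohex-2-en-1-ol F9.
- Acylation with vinyl acetate and immobilised Candida antarctica lipase B (hexane, rt) is expected, by the usual empirical rule for secondary alcohols, to acylate the (R)-enantiomer faster. This gives (R)-2,4,4-trimethylcyclohex-2-en-1-yl acetate F10.
- F10 is separated from the unreacted (S)-alcohol and methanolysed (K2CO3, MeOH) to 6.

**Further compounds**
F1 | step 5 | (S)-3-methyl-6-oxohexyl acetate | CC(=O)OCC[C@@H](C)CCC=O
F2 | step 5 | ethyl (6S)-8-acetoxy-2-(diethoxyphosphoryl)-6-methyloct-2-enoate (E/Z mixture) | CC(=O)OCC[C@@H](C)CCC=C(C(=O)OCC)P(=O)(OCC)OCC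
F3 | step 5 | open-chain 7,8-seco phosphonoacetate (Giese adduct; 5α-H, 9α-H, 10β-CH3, 13S; C8 epimers) | CC(=O)OCC[C@@H](C)CC[C@@H](C(C(=O)OCC)P(=O)(OCC)OCC)[C@@]1(C)CCCC(C)(C)[C@@H]1CC=O
F4 | step 5 | ethyl (13S)-15-acetoxylabd-7-en-17-oate | CC(=O)OCC[C@@H](C)CC[C@H]1C(C(=O)OCC)=CC[C@H]2C(C)(C)CCC[C@]12C
F5 | step 5 | (13S)-labd-7-ene-15,17-diol | OCC[C@@H](C)CC[C@H]1C(CO)=CC[C@H]2C(C)(C)CCC[C@]12C
F6 | step 4 | (S)-2,4,4-trimethylcyclohex-2-en-1-ol | O[C@H]1CCC(C)(C)C=C1C
F7 | step 4 | (S)-2,4,4-trimethylcyclohex-2-en-1-yl pyridine-2-carboxylate | O=C(O[C@H]1CCC(C)(C)C=C1C)c1ccccn1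
F8 | step 4 | 2-{[(1S)-2,6,6-trimethylcyclohex-2-en-1-yl]methyl}-1,3-dioxolane | C1COC(O1)C[C@@H]2C(C)=CCCC2(C)C
F9 | step 3 | racemic 2,4,4-trimethylcyclohex-2-en-1-ol | OC1CCC(C)(C)C=C1C
F10 | step 3 | (R)-2,4,4-trimethylcyclohex-2-en-1-yl acetate | CC(=O)O[C@@H]1CCC(C)(C)C=C1C
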